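## Retrosynthetic overview
1. The dihydropyran is formed last. O1–C2 is made by enantiospecific solvolysis of an acyclic sec-bromide/tert-chloride (a latent bromonium ion), trapped by the ketone oxygen, followed by loss of H+.
2. The cyclohexane is formed just before that. C1'–C2' is made by a bromonium-assisted cation–olefin cyclisation of an acyclic bromochloride primary triflate. An allylic alcohol terminates the cyclisation through a 1,2-H (semipinacol) shift, giving the methyl ketone and setting C1'.
3. The acyclic C15 chain is joined at C1'=C5 by a Horner–Wadsworth–Emmons (HWE) olefination. C4–C5 is made by enolate alkylation with a C5 triflate.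
4. All C–Br and C–Cl stereocentres come from two catalytic enantioselective bromochlorinations, of prenol (sets C3) and of nerol (sets C3' and C4').
5. There is no ring until step 8. The order is cyclohexane (step 8), then pyran (step 9).

Locants: pyran O1, C2 (CMe2), C3 (CHBr), C4 (CH2), C5, C6 (C–CH3). Cyclohexyl C1' (attached to C5), C2' (CH2), C3' (CHBr), C4' (C(Cl)CH3), C5' and C6' (CH2).

Assumption: both antipodes of the Schiff-base ligand are accessible. Stereo-elements that are erased later (E/Z at C1'=C5, the carbinol centre, and C5–H) are carried as mixtures.

## Route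

**Step 1**
Reactants: 1, prenol (3-methylbut-2-en-1-ol)
Product: 2, (R)-2-bromo-3-chloro-3-methylbutan-1-ol
Conditions: NBS, ClTi(OiPr)3, chiral tridentate salicylaldimine–amino alcohol ligand (antipode A, 10–20 mol %), hexanes, −20 °C
Reagents that add atoms: NBS, O=C1CCC(=O)N1Br; chlorotitanium triisopropoxide, CC(C)O[Ti](Cl)(OC(C)C)OC(C)C
Why: Ti-alkoxide-directed catalytic enantioselective bromochlorination of an allylic alcohol adds Br+ and Ti-bound chloride anti and Markovnikov (Cl on CMe2), and the ligand antipode is chosen to give the R C–Br centre that becomes C3.

**Step 2**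
Reactants: 2
Product: 3, (R)-2-bromo-3-chloro-3-methylbutyl trifluoromethanesulfonate
Conditions: Tf2O, pyridine, CH2Cl2, −78 to −20 °C; used crude
Reagents that add atoms: triflic anhydride, O=S(=O)(OS(=O)(=O)C(F)(F)F)C(F)(F)F
Why: This is a standard O-triflation in which the β-Br tempers the primary triflate enough to handle it, and the stereocentre is not touched.

**Step 3**
Reactants: 3; 4, diethyl (2-oxopropyl)phosphonate
Product: 5, diethyl [(5R)-5-bromo-6-chloro-6-methyl-2-oxoheptan-3-yl]phosphonate (epimers at C3)
Conditions: 4, NaH, THF, 0 °C; then 3, −40 to 0 °C
Reagents that add atoms: none (all heavy atoms come from 3 and 4)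
Why: SN2 C-alkylation of a soft, weakly basic β-ketophosphonate enolate on the primary triflate makes C4–C5 without E2, 3-exo closure onto the neopentylic CHBr is slow, and the new P-bearing centre is erased in step 6.

**Step 4**
Reactants: 6, nerol ((2Z)-3,7-dimethylocta-2,6-dien-1-ol)
Product: 7, (2S,3S)-2-bromo-3-chloro-3,7-dimethyloct-6-en-1-ol
Conditions: NBS, ClTi(OiPr)3, ligand antipode B (ent-A, 10–20 mol %), hexanes, −20 °C
Reagents that add atoms: NBS, O=C1CCC(=O)N1Br; chlorotitanium triisopropoxide, CC(C)O[Ti](Cl)(OC(C)C)OC(C)C
Why: The same directed bromochlorination is chemoselective for the allylic-alcohol alkene, anti addition to the Z-alkene gives the (S,S) pair that is the trans Br/Cl relationship of the future ring (C3', C4'), and the opposite ligand antipode is needed because this C–Br centre has the opposite sense to C3.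

**Step 5**
Reactants: 7
Product: 8, (4S,5S)-5-bromo-4-chloro-6-hydroxy-4-methylhexanal
Conditions: O3, CH2Cl2, −78 °C; then Me2S
Reagents that add atoms: ozone, [O-][O+]=O
Why: Ozonolysis with reductive work-up cleaves the only remaining alkene (acetone is lost), and the alkyl halides, the free OH and both stereocentres are inert.

**Step 6**
Reactants: 5; 8
Product: 9, (3E,7S,8S)-8-bromo-3-[(2R)-2-bromo-3-chloro-3-methylbutyl]-7-chloro-9-hydroxy-7-methylnon-3-en-2-one (some Z isomer tolerated)
Conditions: LiCl, i-Pr2NEt, MeCN, 23–40 °C
Reagents that add atoms: none
Why: A Horner–Wadsworth–Emmons olefination under Masamune–Roush conditions uses an amine base too weak to close the bromohydrin to an epoxide or to cause E2, and the alkene geometry does not matter because both isomers give the same C5 cation in step 8.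

**Step 7**
Reactants: 9
Product: 10, (2S,3S,6E)-2-bromo-7-[(2R)-2-bromo-3-chloro-3-methylbutyl]-3-chloro-3-methylnon-6-ene-1,8-diol (epimers at C8)
Conditions: NaBH4, CeCl3·7H2O, MeOH, −40 to 0 °C
Reagents that add atoms: none
Why: Luche 1,2-reduction turns the electron-poor enone, which served as a masked nucleophile, into a nucleophilic allylic alcohol, the halides survive, and the new carbinol centre is destroyed in step 8.

**Step 8** (key step)
Reactants: 10
Product: 11, (5R)-5-bromo-3-[(1S,3S,4S)-3-bromo-4-chloro-4-methylcyclohexyl]-6-chloro-6-methylheptan-2-one (epimers at C3)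
Conditions: Tf2O (1.0 equiv), 2,6-di-tert-butyl-4-methylpyridine (3 equiv), CH2Cl2, −78 °C; then dilute to 0.005 M with HFIP/CH2Cl2, −30 to 0 °C
Reagents that add atoms: none
Why: Proposed new method: the primary OH is triflated selectively and in HFIP the anti C–Br assists ionisation to a C2'–C3' bromonium, which the trisubstituted alkene opens at the CH2 terminus (the CHBr terminus is neopentylic and deactivated by the β-Cl, as in the terminal-attack preference of HOX additions to allyl chloride) through the 6-endo chair of bromonium polyene cyclisations, where backside attack forces Br (and therefore Cl) equatorial and the side chain sits equatorial, fixing C1' as S, after which the β-hydroxy tertiary cation collapses by a 1,2-hydride semipinacol shift to the methyl ketone; the closest known types are sulfonate- and bromonium-initiated cation–olefin cyclisation in HFIP and Prins–pinacol termination.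

**Step 9**
Reactants: 11
Product: 12, laucapyranoid A, (3R)-3-bromo-5-[(1S,3S,4S)-3-bromo-4-chloro-4-methylcyclohexyl]-2,2,6-trimethyl-3,4-dihydro-2H-pyran
Conditions: HFIP (0.01 M), 2,6-di-tert-butyl-4-methylpyridine, 35 °C; then PPTS (cat.), 4 Å MS, CH2Cl2, 23 °C
Reagents that add atoms: none
Why: Proposed new method: only the acyclic tert-chloride has an antiperiplanar Br, so it alone ionises (the ring Br/Cl pair is diequatorial and gauche, hence inert), the resulting enantiopure bromonium is opened at CMe2 by the ketone oxygen (6-endo, Markovnikov, C3–Br never broken, so R is retained), and loss of H5 followed by acid equilibration of any exocyclic isomer gives the tetrasubstituted enol ether; the closest known type is enantiospecific solvolytic cyclisation of vicinal bromochlorides with O-nucleophiles.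

Stereocentre audit:
- C3 is set in step 1.
- C3' and C4' are set in step 4.
- C1' is set in step 8.
- None of these centres is adjacent to an acidic or ionisable site in any later step.
- Because two enantioenriched halves are joined, the minor-enantiomer combinations become diastereomers, which are removed by chromatography at 11 or 12.

## Compound list
1 | prenol | CC(C)=CCO | starting material
2 | (R)-2-bromo-3-chloro-3-methylbutan-1-ol | OC[C@@H](Br)C(C)(C)Cl | intermediate
3 | (R)-2-bromo-3-chloro-3-methylbutyl triflate | FC(F)(F)S(=O)(=O)OC[C@@H](Br)C(C)(C)Cl | intermediate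
4 | diethyl (2-oxopropyl)phosphonate | CCOP(=O)(CC(C)=O)OCC | starting material
5 | diethyl [(5R)-5-bromo-6-chloro-6-methyl-2-oxoheptan-3-yl]phosphonate | CCOP(=O)(OCC)C(C(C)=O)C[C@@H](Br)C(C)(C)Cl | intermediate
6 | nerol | CC(C)=CCC/C(C)=C\CO | starting material
7 | (2S,3S)-2-bromo-3-chloro-3,7-dimethyloct-6-en-1-ol | CC(C)=CCC[C@](C)(Cl)[C@@H](Br)CO | intermediate
8 | (4S,5S)-5-bromo-4-chloro-6-hydroxy-4-methylhexanal | O=CCC[C@](C)(Cl)[C@@H](Br)CO | intermediate
9 | enone, major E isomer | CC(=O)/C(C[C@@H](Br)C(C)(C)Cl)=C/CC[C@](C)(Cl)[C@@H](Br)CO | intermediate
10 | allylic alcohol diol (carbinol epimers) | CC(O)/C(C[C@@H](Br)C(C)(C)Cl)=C/CC[C@](C)(Cl)[C@@H](Br)CO | intermediate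
11 | cyclohexyl methyl ketone (epimers at the α-carbon) | CC(=O)C(C[C@@H](Br)C(C)(C)Cl)[C@H]1CC[C@](C)(Cl)[C@@H](Br)C1 | intermediate
12 | laucapyranoid A | CC1=C([C@H]2CC[C@](C)(Cl)[C@@H](Br)C2)C[C@@H](Br)C(C)(C)O1 | target

## Totals
Total steps: 9. Longest linear sequence: 7 (steps 1, 2, 3, 6, 7, 8, 9).

## Three steps most likely to fail
1. **Step 8.**
   - Risks: 5-exo opening of the bromonium, Br+ transfer to the alkene, triflation or ionisation of the allylic alcohol, and competing ionisation of the neighbouring tert-chloride.
   - Fallback: form the ring first and install the halogens by a stereospecific relay.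
     - Make an (S)-4-substituted 1-methylcyclohexene carrying the same side chain by asymmetric Diels–Alder reaction of isoprene.
     - Treat it with NBS/H2O and then base to give the epoxide syn to the side chain.
     - Open the epoxide trans-diaxially at CH with LiCl/AcOH, giving a sec-Cl and a tert-OH.
     - Convert this with HBr to the diaxial tert-bromide/sec-chloride.
     - Apply the classical thermal diaxial→diequatorial 1,2-dihalide interchange to reach the 3'-Br(eq)/4'-Cl(eq) array.
2. **Step 9.**
   - Risks: 5-exo O-attack, Br+ abstraction by the enol ether product, and formation of the exocyclic enol ether or an HFIP ketal.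
   - Fallback: make the other C–O bond instead. Solvolyse 11 in aqueous HFIP or aqueous acetone so that water opens the same bromonium at CMe2, giving the tertiary bromohydrin with C3 retained. Then close O1–C6 by acid-catalysed hemiketalisation and dehydration of the δ-hydroxy ketone.
3. **Step 6, together with step 3.**
   - Risks: a hindered α-branched phosphonate in the olefination, O-alkylation in step 3, and base-sensitive partners.
   - Fallback: form C4–C5 after ring closure.
     - Cross-metathesise 7 with methyl vinyl ketone at the prenyl terminus.
     - Carry out the Luche reduction and the step 8 closure to give 1-[(3S,4S)-3-bromo-4-chloro-4-methylcyclohexyl]propan-2-one (side chain cis to Br).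
     - Convert this ketone to its thermodynamic silyl enol ether, generate the lithium enolate, and alkylate it with triflate 3 to reach 11.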